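**Strategy.** Both flavan units derive from one monomer. The C4–C6 interflavan bond is made last, by silver-mediated activation of a 4-benzylsulfanyl flavan-3-ol in the presence of the free flavan-3,4-diol. The plan rests on reading the trans-3,4-diol of the pyran ring (ring C) of the lower, diol-bearing unit, C3 and C4 lying between C2 and C4a, as a masked cis C3=C4 alkene. Ring-closing metathesis of an acyclic (S)-1-arylallyl 2-vinylaryl ether, made by iridium-catalysed asymmetric allylic etherification, forms the C3–C4 bond and closes ring C in one operation. The C2 stereocentre then relays C3 and C4 by bromohydrin formation, syn-epoxide closure and anti opening.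

Key step: step 7

**Assumptions.** Flavonoid numbering is used (O1, C2, C3, C4, C4a, C5–C8, C8a; ring A is the benzo ring, ring C the pyran ring). α is the face of ring C that carries the 2-aryl group, β the opposite face. In step 6 the antipode of the phosphoramidite ligand is taken that delivers the (S)-ether 8; both antipodes are commercial. The flavene 9 has the same spatial arrangement at C2 as the target, and the descriptor changes from S to R only because C3 gains priority over the aryl group once it is oxygenated or brominated.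

**Step 1**
Reactants: 1 2,3,4-trihydroxybenzaldehyde
Product: 2 3,4-bis(benzyloxy)-2-hydroxybenzaldehyde
Conditions: BnBr (2.1 equiv), K2CO3 (2.1 equiv), acetone, reflux
Reagents that add atoms: benzyl bromide, BrCc1ccccc1
Why: Williamson ether synthesis in which the 2-hydroxyl, held in a hydrogen bond to the formyl group, is the least nucleophilic, so two equivalents of benzyl bromide should etherify the 3- and 4-hydroxyls selectively.

**Step 2**
Reactants: 2 3,4-bis(benzyloxy)-2-hydroxybenzaldehyde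
Product: 3 2,3-bis(benzyloxy)-6-ethenylphenol
Conditions: Ph3PCH3Br (2.5 equiv), KOtBu (2.5 equiv), THF, 0 °C to rt
Reagents that add atoms: methyltriphenylphosphonium bromide, C[P+](c1ccccc1)(c1ccccc1)c1ccccc1.[Br-]
Why: Wittig methylenation, the excess ylide first deprotonating the phenol and then converting the formyl group of the phenoxide into the vinyl group, as is usual for salicylaldehydes.

**Step 3**
Reactants: 4 3,4-bis(benzyloxy)benzaldehyde
Product: 5 ethyl (2E)-3-[3,4-bis(benzyloxy)phenyl]prop-2-enoate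
Conditions: Ph3P=CHCO2Et (1.2 equiv), toluene, 90 °C
Reagents that add atoms: ethyl (triphenylphosphoranylidene)acetate, CCOC(=O)C=P(c1ccccc1)(c1ccccc1)c1ccccc1
Why: Wittig olefination with a stabilised ylide, which should give the E-cinnamate.

**Step 4**
Reactants: 5 ethyl (2E)-3-[3,4-bis(benzyloxy)phenyl]prop-2-enoate
Product: 6 (2E)-3-[3,4-bis(benzyloxy)phenyl]prop-2-en-1-ol
Conditions: iBu2AlH (2.5 equiv), CH2Cl2, −78 to 0 °C; aqueous Rochelle salt
Reagents that add atoms: none
Why: 1,2-reduction of the conjugated ester by the aluminium hydride, which should give the allylic alcohol without touching the alkene or the benzyl ethers.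

**Step 5**
Reactants: 6 (2E)-3-[3,4-bis(benzyloxy)phenyl]prop-2-en-1-ol
Product: 7 (2E)-3-[3,4-bis(benzyloxy)phenyl]prop-2-en-1-yl methyl carbonate
Conditions: ClCO2Me (1.3 equiv), pyridine, CH2Cl2, 0 °C
Reagents that add atoms: methyl chloroformate, COC(Cl)=O
Why: O-acylation of the primary allylic alcohol, which installs the carbonate leaving group needed for allyl-metal formation.

**Step 6**
Reactants: 3 2,3-bis(benzyloxy)-6-ethenylphenol; 7 (2E)-3-[3,4-bis(benzyloxy)phenyl]prop-2-en-1-yl methyl carbonate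
Product: 8 1,2-bis(benzyloxy)-3-({(1S)-1-[3,4-bis(benzyloxy)phenyl]prop-2-en-1-yl}oxy)-4-ethenylbenzene
Conditions: 3, LiN(SiMe3)2 (1.0 equiv), THF, 0 °C; then 7, [Ir(cod)Cl]2 (2 mol%), O,O'-(1,1'-binaphthalene-2,2'-diyl) N,N-bis(1-phenylethyl)phosphoramidite (4 mol%), THF, 50 °C
Reagents that add atoms: none
Why: Iridium-catalysed asymmetric allylic etherification, in which the lithium aryloxide attacks the aryl-substituted terminus of the allyl-iridium intermediate to give the branched ether, the chiral cyclometalated phosphoramidite complex setting the future C2 stereocentre as S.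

**Step 7**
Reactants: 8 1,2-bis(benzyloxy)-3-({(1S)-1-[3,4-bis(benzyloxy)phenyl]prop-2-en-1-yl}oxy)-4-ethenylbenzene
Product: 9 (2S)-7,8-bis(benzyloxy)-2-[3,4-bis(benzyloxy)phenyl]-2H-chromene
Conditions: second-generation Grubbs catalyst RuCl2(=CHPh)(H2IMes)(PCy3) (5 mol%), 1,4-benzoquinone (10 mol%), CH2Cl2 (0.01 M), 40 °C
Reagents that add atoms: none
Why: The ruthenium alkylidene engages one terminal alkene, and a [2+2] cycloaddition and cycloreversion sequence through a ruthenacyclobutane joins the two inner alkene carbons as C3=C4 while ethene is expelled, which drives the reaction. The closest known reaction type is ring-closing metathesis of 2-vinylaryl allyl ethers to 2H-chromenes. Ring C (O1–C2–C3–C4–C4a–C8a) closes as a six-membered ring by ring-closing diene metathesis, the cis geometry of the new alkene being imposed by the ring. No new stereocentre is created; C2 is a spectator under the neutral conditions and afterwards directs both additions to the C3=C4 bond. The step needs ring closure to outrun cross-metathesis dimerisation and ruthenium hydride isomerisation of the allylic ether, which the ortho placement of the two alkenes on the aryl ether, high dilution and the benzoquinone additive should secure.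

**Step 8**
Reactants: 9 (2S)-7,8-bis(benzyloxy)-2-[3,4-bis(benzyloxy)phenyl]-2H-chromene
Product: 10 (2R,3S,4R)-7,8-bis(benzyloxy)-2-[3,4-bis(benzyloxy)phenyl]-3-bromochroman-4-ol (3β-Br, 4α-OH)
Conditions: NBS (1.05 equiv), THF/H2O (5:1), 0 °C, dark
Reagents that add atoms: N-bromosuccinimide, O=C1CCC(=O)N1Br; water, O
Why: Bromohydrin formation, in which the bromonium ion forms on the β face anti to the 2-aryl group and water opens it at benzylic C4 (cation stabilised by O1 and the 7-benzyloxy group) anti to bromine, which should give the 2,3-trans-3,4-trans bromohydrin.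

**Step 9**
Reactants: 10 (2R,3S,4R)-7,8-bis(benzyloxy)-2-[3,4-bis(benzyloxy)phenyl]-3-bromochroman-4-ol
Product: 12 (2R,3R,4S)-7,8-bis(benzyloxy)-2-[3,4-bis(benzyloxy)phenyl]chromane-3,4-diol, via syn-epoxide 11 (not isolated)
Conditions: NaOH (1 M aq., 1.5 equiv), 1,4-dioxane, 0 °C to rt; then NaH2PO4 buffer (pH 6), rt
Reagents that add atoms: water, O
Why: Intramolecular Williamson closure by the C4 alkoxide inverts C3 and places the epoxide oxygen on the α face syn to the 2-aryl group, and the labile benzylic epoxide is then opened by water at C4 anti to the C3 oxygen and to the aryl group (SN1-like, β attack), which should give the 2,3-cis-3,4-trans diol and so sets C3 as R and C4 as S.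

**Step 10**
Reactants: 12 (2R,3R,4S)-7,8-bis(benzyloxy)-2-[3,4-bis(benzyloxy)phenyl]chromane-3,4-diol
Product: 13 (2R,3R,4S)-2-(3,4-dihydroxyphenyl)chromane-3,4,7,8-tetrol (isomelacacidin, epimesquitol-4β-ol)
Conditions: H2 (1 atm), 10% Pd/C, EtOAc/MeOH (1:1), rt, stopped at full debenzylation
Reagents that add atoms: none
Why: Hydrogenolysis of the four aryl benzyl ethers, which are cleaved much faster than a secondary benzylic alcohol in a neutral medium, so the C4 hydroxyl and all stereocentres should survive.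

**Step 11**
Reactants: 13 (2R,3R,4S)-2-(3,4-dihydroxyphenyl)chromane-3,4,7,8-tetrol (one part of the material)
Product: 14 (2R,3S,4S)-4-(benzylsulfanyl)-2-(3,4-dihydroxyphenyl)chromane-3,7,8-triol (4β-benzylsulfanylepimesquitol)
Conditions: BnSH (10 equiv), AcOH/EtOH (1:4), 80 °C, N2
Reagents that add atoms: phenylmethanethiol, SCc1ccccc1
Why: Acid-catalysed SN1 thiolysis, in which the C4 hydroxyl ionises to the benzylic cation stabilised by the 7-hydroxyl (para-quinone methide) and the thiol captures it on the β face trans to the 3-hydroxyl and the 2-aryl group, the excess thiol suppressing self-condensation.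

**Step 12**
Reactants: 14 (2R,3S,4S)-4-(benzylsulfanyl)-2-(3,4-dihydroxyphenyl)chromane-3,7,8-triol; 13 (2R,3R,4S)-2-(3,4-dihydroxyphenyl)chromane-3,4,7,8-tetrol (4 equiv)
Product: 15 (2R,3R,4S)-2-(3,4-dihydroxyphenyl)-6-[(2R,3R,4S)-2-(3,4-dihydroxyphenyl)-3,7,8-trihydroxychroman-4-yl]chromane-3,4,7,8-tetrol (epimesquitol-(4β→6)-epimesquitol-4β-ol)
Conditions: AgBF4 (2.5 equiv), THF, 0 °C, dark, N2; separation from the C5-linked isomer and recovered 13
Reagents that add atoms: none
Why: Thiophilic activation followed by Friedel–Crafts alkylation, in which the silver ion abstracts the benzylthiolate from C4 of 14 and the cation is attacked by C6 of 13 (para to O1, ortho to the 7-hydroxyl) on the β face anti to the 3-hydroxyl and 2-aryl group, setting the interflavan stereocentre as S while the 4-hydroxyl of 13 is not ionised by the silver salt.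

**Compound list**
1 | 2,3,4-trihydroxybenzaldehyde | O=Cc1ccc(O)c(O)c1O | starting material
2 | 3,4-bis(benzyloxy)-2-hydroxybenzaldehyde | O=Cc1ccc(OCc2ccccc2)c(OCc2ccccc2)c1O | intermediate
3 | 2,3-bis(benzyloxy)-6-ethenylphenol | C=Cc1ccc(OCc2ccccc2)c(OCc2ccccc2)c1O | intermediate
4 | 3,4-bis(benzyloxy)benzaldehyde | O=Cc1ccc(OCc2ccccc2)c(OCc2ccccc2)c1 | starting material
5 | ethyl (2E)-3-[3,4-bis(benzyloxy)phenyl]prop-2-enoate | CCOC(=O)/C=C/c1ccc(OCc2ccccc2)c(OCc2ccccc2)c1 | intermediate
6 | (2E)-3-[3,4-bis(benzyloxy)phenyl]prop-2-en-1-ol | OC/C=C/c1ccc(OCc2ccccc2)c(OCc2ccccc2)c1 | intermediate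
7 | (2E)-3-[3,4-bis(benzyloxy)phenyl]prop-2-en-1-yl methyl carbonate | COC(=O)OC/C=C/c1ccc(OCc2ccccc2)c(OCc2ccccc2)c1 | intermediate
8 | 1,2-bis(benzyloxy)-3-({(1S)-1-[3,4-bis(benzyloxy)phenyl]prop-2-en-1-yl}oxy)-4-ethenylbenzene | C=Cc1ccc(OCc2ccccc2)c(OCc2ccccc2)c1O[C@@H](C=C)c1ccc(OCc2ccccc2)c(OCc2ccccc2)c1 | intermediate
9 | (2S)-7,8-bis(benzyloxy)-2-[3,4-bis(benzyloxy)phenyl]-2H-chromene | C1=C[C@@H](c2ccc(OCc3ccccc3)c(OCc3ccccc3)c2)Oc2c1ccc(OCc1ccccc1)c2OCc1ccccc1 | intermediate
10 | (2R,3S,4R)-7,8-bis(benzyloxy)-2-[3,4-bis(benzyloxy)phenyl]-3-bromochroman-4-ol | c1cc2c(c(OCc3ccccc3)c1OCc1ccccc1)O[C@H](c1ccc(OCc3ccccc3)c(OCc3ccccc3)c1)[C@@H](Br)[C@@H]2O | intermediate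
11 | (2R,3R,4R)-7,8-bis(benzyloxy)-2-[3,4-bis(benzyloxy)phenyl]-3,4-epoxychromane (epoxide oxygen cis to the 2-aryl group) | c1cc2c(c(OCc3ccccc3)c1OCc1ccccc1)O[C@H](c1ccc(OCc3ccccc3)c(OCc3ccccc3)c1)[C@@H]1O[C@H]21 | intermediate
12 | (2R,3R,4S)-7,8-bis(benzyloxy)-2-[3,4-bis(benzyloxy)phenyl]chromane-3,4-diol | c1cc2c(c(OCc3ccccc3)c1OCc1ccccc1)O[C@H](c1ccc(OCc3ccccc3)c(OCc3ccccc3)c1)[C@H](O)[C@H]2O | intermediate
13 | (2R,3R,4S)-2-(3,4-dihydroxyphenyl)chromane-3,4,7,8-tetrol | c1cc2c(c(O)c1O)O[C@H](c1ccc(O)c(O)c1)[C@H](O)[C@H]2O | intermediate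
14 | (2R,3S,4S)-4-(benzylsulfanyl)-2-(3,4-dihydroxyphenyl)chromane-3,7,8-triol | c1cc2c(c(O)c1O)O[C@H](c1ccc(O)c(O)c1)[C@H](O)[C@H]2SCc1ccccc1 | intermediate
15 | (2R,3R,4S)-2-(3,4-dihydroxyphenyl)-6-[(2R,3R,4S)-2-(3,4-dihydroxyphenyl)-3,7,8-trihydroxychroman-4-yl]chromane-3,4,7,8-tetrol | Oc1ccc([C@H]2Oc3c(ccc(O)c3O)[C@H](c3cc4c(c(O)c3O)O[C@H](c3ccc(O)c(O)c3)[C@H](O)[C@H]4O)[C@H]2O)cc1O | target

**Totals.** Total step count: 12. Longest linear sequence: 10 steps (4 → 5 → 6 → 7 → 8 → 9 → 10 → 12 → 13 → 14 → 15; the branch 1 → 2 → 3 joins at step 6).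

**Steps most likely to fail**

Step 12. The C4 cation may be intercepted at C5 of ring A or at the hydroxyl oxygens of 13, and the product may be alkylated again, so regio- and chemoselectivity may be low. The fallback sets out from 12 and comes back at the target 15, and moves the coupling to the benzyl ether series. Thioetherification of 12 (BnSH, BF3·OEt2, CH2Cl2, −20 °C) should give (2R,3S,4S)-4-(benzylsulfanyl)-7,8-bis(benzyloxy)-2-[3,4-bis(benzyloxy)phenyl]chroman-3-ol F7. Coupling of F7 with an excess of 12 (AgBF4, CH2Cl2/THF, −20 °C), where the soft aryl ether nucleophile, the non-polar medium and the low temperature favour C-alkylation at C6 and the isomers can be separated on silica, should give the octa-O-benzyl ether of the target F8. Hydrogenolysis (H2, 10% Pd/C, EtOAc/MeOH) then gives 15.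

Step 6. The 2,6-disubstituted phenoxide is a hindered nucleophile and the electron-rich 1-arylallyl ether may re-ionise at iridium, so attack may drift to the linear terminus and the enantiomeric purity may erode with time. The fallback sets out from 4 and 3 and comes back at 8. Enantioselective zinc-mediated addition of trimethylsilylacetylene to 4 (ZnMe2, chiral amino alcohol ligand, toluene) should give (1S)-1-[3,4-bis(benzyloxy)phenyl]-3-(trimethylsilyl)prop-2-yn-1-ol F1. Mitsunobu etherification with 3 (PPh3, diisopropyl azodicarboxylate, toluene, 0 °C) proceeds with inversion and should give the silylated aryl propargyl ether 1,2-bis(benzyloxy)-3-({(1R)-1-[3,4-bis(benzyloxy)phenyl]-3-(trimethylsilyl)prop-2-yn-1-yl}oxy)-4-ethenylbenzene F2. K2CO3 in MeOH removes the silyl group to give 1,2-bis(benzyloxy)-3-({(1S)-1-[3,4-bis(benzyloxy)phenyl]prop-2-yn-1-yl}oxy)-4-ethenylbenzene F3. Semihydrogenation over Lindlar catalyst (Pd/CaCO3 poisoned with Pb(OAc)2, quinoline, H2) returns 8.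

Step 8. Electrophilic bromine may attack the activated ring A (C6) or ring B in competition with the alkene, and the benzylic cation may be captured by water syn to bromine, which leads to a bromohydrin that cannot close to the epoxide. The fallback sets out from 9 and comes back at 12. Hydroboration and oxidation (BH3·SMe2, THF; then NaOH, H2O2) places the hydroxyl at C3 anti to the aryl group and should give the 2,3-trans alcohol (2R,3S)-7,8-bis(benzyloxy)-2-[3,4-bis(benzyloxy)phenyl]chroman-3-ol F4. Dess–Martin periodinane oxidation gives (2R)-7,8-bis(benzyloxy)-2-[3,4-bis(benzyloxy)phenyl]chroman-3-one F5. LiBH(s-Bu)3 in THF at −78 °C delivers hydride anti to the 2-aryl group and should give the 2,3-cis alcohol (2R,3R)-7,8-bis(benzyloxy)-2-[3,4-bis(benzyloxy)phenyl]chroman-3-ol F6. Benzylic oxidation with DDQ in wet CH2Cl2 (hydride abstraction at C4, water captured on the β face trans to the 3-hydroxyl) returns 12.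

**Further compounds**
F1 | step 6 | (1S)-1-[3,4-bis(benzyloxy)phenyl]-3-(trimethylsilyl)prop-2-yn-1-ol | O[C@H](C#C[Si](C)(C)C)c1ccc(OCc2ccccc2)c(OCc2ccccc2)c1
F2 | step 6 | 1,2-bis(benzyloxy)-3-({(1R)-1-[3,4-bis(benzyloxy)phenyl]-3-(trimethylsilyl)prop-2-yn-1-yl}oxy)-4-ethenylbenzene | C=Cc1ccc(OCc2ccccc2)c(OCc2ccccc2)c1O[C@@H](C#C[Si](C)(C)C)c1ccc(OCc2ccccc2)c(OCc2ccccc2)c1
F3 | step 6 | 1,2-bis(benzyloxy)-3-({(1S)-1-[3,4-bis(benzyloxy)phenyl]prop-2-yn-1-yl}oxy)-4-ethenylbenzene | C=Cc1ccc(OCc2ccccc2)c(OCc2ccccc2)c1O[C@@H](C#C)c1ccc(OCc2ccccc2)c(OCc2ccccc2)c1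
F4 | step 8 | (2R,3S)-7,8-bis(benzyloxy)-2-[3,4-bis(benzyloxy)phenyl]chroman-3-ol | c1cc2c(c(OCc3ccccc3)c1OCc1ccccc1)O[C@H](c1ccc(OCc3ccccc3)c(OCc3ccccc3)c1)[C@@H](O)C2
F5 | step 8 | (2R)-7,8-bis(benzyloxy)-2-[3,4-bis(benzyloxy)phenyl]chroman-3-one | c1cc2c(c(OCc3ccccc3)c1OCc1ccccc1)O[C@H](c1ccc(OCc3ccccc3)c(OCc3ccccc3)c1)C(=O)C2
F6 | step 8 | (2R,3R)-7,8-bis(benzyloxy)-2-[3,4-bis(benzyloxy)phenyl]chroman-3-ol | c1cc2c(c(OCc3ccccc3)c1OCc1ccccc1)O[C@H](c1ccc(OCc3ccccc3)c(OCc3ccccc3)c1)[C@H](O)C2
F7 | step 12 | (2R,3S,4S)-4-(benzylsulfanyl)-7,8-bis(benzyloxy)-2-[3,4-bis(benzyloxy)phenyl]chroman-3-ol | c1cc2c(c(OCc3ccccc3)c1OCc1ccccc1)O[C@H](c1ccc(OCc3ccccc3)c(OCc3ccccc3)c1)[C@H](O)[C@H]2SCc1ccccc1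
F8 | step 12 | octa-O-benzyl ether of 15 (all eight phenolic hydroxyls benzylated; configuration as in 15) | c9ccccc9COc1ccc([C@H]2Oc3c(ccc(OCc9ccccc9)c3OCc9ccccc9)[C@H](c3cc4c(c(OCc9ccccc9)c3OCc9ccccc9)O[C@H](c3ccc(OCc9ccccc9)c(OCc9ccccc9)c3)[C@H](O)[C@H]4O)[C@H]2O)cc1OCc9ccccc9
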